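- A chain once begun stays counted, living or dead, so the average length in midnight and in winter is the monomer in chains divided by a count that doesn't shrink.

the same everywhere: initiator 3.5 mM

| charge | free monomer | transfer agent | protic impurity | remark | time |
|---|---|---|---|---|---|
| violet | 0.37 M | 3.7 mM | 0.018 M | run made earlier |  |
| teal | 0.37 M | 3.7 mM | 0.028 M | run made earlier |  |
| amber | 0.55 M | 3.7 mM | 0.037 M | run made earlier |  |
| midnight | 0.37 M | 3.70 mM | 0.0370 M |  | 30 min |
| winter | 0.37 M | 3.70 mM | 0.0370 M |  | 10 min |

| run | time / min | monomer in chains / % |
|---|---|---|
| violet | 2.50 | 11.5 |
| violet | 4.00 | 18.8 |
| violet | 6.00 | 26.7 |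
| violet | 10.0 | 39.4 |
| violet | 20.0 | 62.0 |
| violet | 30.0 | 73.6 |
| teal | 5.00 | 22.5 |
| teal | 10.0 | 38.1 |
| teal | 15.0 | 50.2 |
| teal | 20.0 | 60.7 |
| teal | 25.0 | 66.9 |
| teal | 30.0 | 72.0 |
| amber | 6.00 | 26.7 |
| amber | 12.0 | 44.9 |
| amber | 20.0 | 60.8 |
| amber | 25.0 | 67.9 |
| amber | 30.0 | 72.2 |

(standard deviation of a reading: 0.5 percentage points)

- which of the two ends with the longer chains by the average number of monomer units in a chain (chains begun, living or dead) ("neither" if they lie within 10%) (midnight / winter / neither)
- average number of monomer units in a chain (chains begun, living or dead) at the end, midnight
- average number of monomer units in a chain (chains begun, living or dead) at the end, winter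

- the average divides the monomer in chains by the number of chains begun, living and dead together
- the earlier runs do not show the number of chains; that part of a forecast is a guess

- One pair of readings looks wrong: violet at 6.00 min and amber at 6.00 min both show 26.7% of their free monomer in chains, though amber was charged with 0.55 M of free monomer against 0.37 M, and with twice the protic impurity.
- Work with the fraction left and this clears up: minus the log of the fraction left, divided by the time, reads 0.0518 min⁻¹ in both runs, a time constant of 19.3 min. In these two runs a monomer's chance per minute doesn't follow the charge (pseudo-first-order).
- Midnight is charged with amber's molarity of protic impurity, but that is 10.0% of its free monomer against 6.73% in amber, so I don't take amber's 72.2% for it.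
- At 30.0 min, dividing each reading by one minus its run's impurity share gives 77.4% for violet, 77.9% for teal and 77.4% for amber, so I read the impurity as taking its own share of the free monomer. Amber's figure then gives midnight 69.7% in chains.
- For winter, the same division of violet's 39.4% at 10.0 min gives 41.4%, and so 37.3% in chains at 10 min.
- The runs don't show the chains, so this step is my guess: one chain per initiator. Dividing the charges gives 106, the full length, the units per chain if the whole free monomer charge went into chains begun that way. The average length is the full length times the fraction in chains, which gives 73.6 for midnight and 39.4 for winter, so midnight is longer.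
- The forecast also names midnight, but at 20 and 12 units, lower than mine, on these grounds: “The impurity does not kill the rate, so at most it transfers, restarting chains.”
- The simulation gives 74.1 units for midnight and 40.4 for winter, so midnight ends longer, and the difference in time is the main reason for that gap: winter's 40.4 units become 74.1 when it is read at midnight's 30 min.

    living end + transfer agent → dead chain (kL = 3.50 L mol⁻¹ min⁻¹)
    free monomer + initiator → living end + monomer in chains (k = 4.90 L mol⁻¹ min⁻¹)
    free monomer + living end → monomer in chains + living end, rate k3*[living end]*[free monomer] (k = 17.0 L mol⁻¹ min⁻¹)
    protic impurity + free monomer → quenched substrate (k = 1.40 L mol⁻¹ min⁻¹)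

- At 30.0 min midnight holds 0.00253 M of living ends and 9.73 × 10⁻⁴ M of dead chains, together 3.50 mM, the initiator charge, so the full length times its 70.1% in chains gives 74.1. The neighbour of midnight charged with 0.0014 M of initiator has a full length of 264, and its 40.4% in chains gives 107, against its simulated length of 107.

The earlier runs and the new flask are simulated on assumed constants, noise included.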